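At the reading, 2.0 h after the start, you want to know how long the chains are and how much Z has reacted.

Z 0.050 M; G 0.2 mol%; E 18 µM; time 2.0 h

    Z + X → Q + J (k1 = 30 M⁻¹ min⁻¹)
    Z + Q → J + Q, rate k2*[Q]*[Z] (k2 = 330 M⁻¹ min⁻¹)
    G → X (k3 = 0.21 min⁻¹)
    X + E → X.E (k4 = 2.2 × 10⁵ M⁻¹ min⁻¹)

1. average number of monomer units in a chain (chains begun, living or dead) at 2.0 h
2. part of the Z that has reacted at 2.0 h

- the average divides the monomer in chains by the number of chains begun, living and dead together
- run time (flask): 2.0 h

**Fastest rung.** In this flask X has a half-life of 0.18 min against E and 0.46 min against Z, both as charged, and each is shorter than the 0.055 h in which G releases it. So X is taken about as it appears, and each unit of the 100 µM of G ends either on E or as a chain.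

**The balance.** E is charged at 18 µM, less than G, and is the limiting reagent of that capture. My own reckoning subtracts: the surviving charge, G charged minus E charged, is 82.0 µM. To test this, take the selectivity factor for E over Z, 7330. While 82.0 µM of chains start, E falls by this estimate to <0.001% of its charge, so the subtraction stands.

**Slow rungs.** No step in the scheme ends a chain, so Z then decays pseudo-first-order with a half-life of 25.6 min. That is longer than G's half-life and shorter than the run. Allowing a late start of one mean life of G, I commit to 95.6% reacted and an average of 583.

**The forecast.** It gives 582 and 95.4%, slightly below mine, on this ground: “All remaining X then starts chains”.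

**The flask.** The simulation gives 582 and 95.4%. At the reading this flask holds 8.20 × 10⁻⁵ M of Q and 1.80 × 10⁻⁵ M of X.E, the surviving charge and the charge of E. The depletion of G, of which 0% is left at the reading, has the largest single effect on the average in this flask: with G held at its charge, the average falls from 582 to 82.2. In the neighbour flask, charged with 7.2 × 10⁻⁵ M of E, the surviving charge is 28.0 µM, which with its 65.5% reacted gives 1170, and that flask reads 2.89 × 10⁻⁵ M of Q and an average of 1130.

All constants are invented.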